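**Plan**

- Retrosynthesis first removes the C10 acetate, the C8 methacrylate and the C10 hydroxyl/methyl pair (radical hydration of a C10=C14 methylene ketone). What remains in the ten-membered ring C1–C10 is the array C8 carbinol – C9 methylene – C10(=CH2) – C1 ketone, which is a homoallylic alcohol.
- C8–C9 is therefore cut by an intramolecular Barbier SE2' allylation between a C8 aldehyde on the butenolide carbon C7 and a 2-(bromomethyl)enone (C1/C10/C14); this bond closes the carbocycle.
- The butenolide (O–C6, C7=C11, C12) is cut at C11–C13 (Stille), C7–C8 (cuprate), O–C12 (lactonisation) and C6–C7 (alkynylation of an enal with methyl propiolate). C1–C10 is cut to a Baylis–Hillman reaction on the aldehyde obtained from geranyl acetate (C1–C6, C15).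
- Forward order: open chain, then the C1/C10/C14 terminus (masked as a methylene-dioxane), C6–C7, the epoxide ring, the butenolide ring, the ten-membered ring, and last the C10 oxygen and the two esters.
- Stereochemistry: C6 by catalyst control (zinc–ProPhenol alkynylation); C4/C5 relayed from C6 by hydroxyl-directed threo epoxidation of the E-alkene (A1,3 strain); C8 by the cyclic transition state of the macrocyclisation; C10 by O2 capture on the outer face of the formed ring.

Key step: step 17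

Assumption: (S,S)-ProPhenol is taken to give the 4R carbinol 11; if the sense of induction is the opposite, the (R,R)-ligand is used and nothing else changes.

Remark: compounds 6–9 are racemic at the carbon that becomes C1, so 11–22 are mixtures of two epimers at that carbon only. It is left undefined in the SMILES and is erased in step 16. After step 17 acidic media are avoided, because the 4,5-epoxide can open transannularly onto the C1 ketone.

**Route**

Step 1
Reactants: 1 geranyl acetate
Product: 2 (2E)-6,7-epoxy-3,7-dimethyloct-2-en-1-yl acetate (racemic)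
Conditions: mCPBA (1.0 equiv), NaHCO3, CH2Cl2, 0 °C
Reagents that add atoms: mCPBA, OOC(=O)c1cccc(Cl)c1
Why: Prilezhaev epoxidation selects the electron-rich remote trisubstituted alkene over the one deactivated by the allylic acetate; the new stereocentre is destroyed in step 2, so it needs no control.

Step 2
Reactants: 2 (2E)-6,7-epoxy-3,7-dimethyloct-2-en-1-yl acetate
Product: 4 (2E)-3-methyl-6-oxohex-2-en-1-yl acetate, via diol 3 (not isolated)
Conditions: H5IO6 (1.1 equiv), THF/H2O, 0 °C
Reagents that add atoms: none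
Why: Periodic acid hydrolyses the epoxide to diol 3 (water enters at the tertiary carbon) and cleaves it by Malaprade glycol fission to the C1 aldehyde and acetone, leaving the allylic acetate and the trisubstituted alkene untouched.

Step 3
Reactants: 4 (2E)-3-methyl-6-oxohex-2-en-1-yl acetate; 5 methyl acrylate
Product: 6 methyl (6E)-8-acetoxy-3-hydroxy-6-methyl-2-methylideneoct-6-enoate (racemic)
Conditions: 5 (3 equiv), DABCO (1 equiv), dioxane/H2O 1:1, rt
Reagents that add atoms: methyl acrylate 5, C=CC(=O)OC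
Why: Morita–Baylis–Hillman reaction of an unhindered aliphatic aldehyde joins C1 to C10 and brings in the methylene C9 and the future C14; the carbinol forms racemic, which is harmless because C1 ends as a ketone.

Step 4
Reactants: 6 methyl (6E)-8-acetoxy-3-hydroxy-6-methyl-2-methylideneoct-6-enoate
Product: 7 (6E)-6-methyl-2-methylideneoct-6-ene-1,3,8-triol (racemic)
Conditions: DIBAL-H (7 equiv), CH2Cl2, −78 → 0 °C; Rochelle salt
Reagents that add atoms: none
Why: DIBAL-H reduces the acrylate ester in the 1,2-sense to the allylic alcohol, as is routine for Baylis–Hillman esters, and cleaves the acetate in the same operation.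

Step 5
Reactants: 7 (6E)-6-methyl-2-methylideneoct-6-ene-1,3,8-triol
Product: 8 (2E)-5-(2,2-dimethyl-5-methylidene-1,3-dioxan-4-yl)-3-methylpent-2-en-1-ol (racemic)
Conditions: 2,2-dimethoxypropane, PPTS (cat.), CH2Cl2, 0 °C → rt
Reagents that add atoms: 2,2-dimethoxypropane, COC(C)(C)OC
Why: Acid-catalysed transketalisation gives the thermodynamically favoured six-membered acetonide of the 2-methylene-1,3-diol, while the remote primary allylic hydroxyl has no partner for a cyclic ketal and stays free.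

Step 6
Reactants: 8 (2E)-5-(2,2-dimethyl-5-methylidene-1,3-dioxan-4-yl)-3-methylpent-2-en-1-ol
Product: 9 (2E)-5-(2,2-dimethyl-5-methylidene-1,3-dioxan-4-yl)-3-methylpent-2-enal (racemic)
Conditions: activated MnO2 (20 equiv), CH2Cl2, rt
Reagents that add atoms: none
Why: MnO2 oxidises the primary allylic alcohol chemoselectively to the E-enal (allylic oxidation, as in geraniol to geranial).

Step 7
Reactants: 9 (2E)-5-(2,2-dimethyl-5-methylidene-1,3-dioxan-4-yl)-3-methylpent-2-enal; 10 methyl propiolate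
Product: 11 methyl (4R,5E)-8-(2,2-dimethyl-5-methylidene-1,3-dioxan-4-yl)-4-hydroxy-6-methyloct-5-en-2-ynoate
Conditions: (S,S)-ProPhenol (10 mol%), Me2Zn (3 equiv), 10 (3 equiv), toluene, 0–4 °C
Reagents that add atoms: methyl propiolate 10, C#CC(=O)OC
Why: Dinuclear zinc–ProPhenol asymmetric alkynylation, a reaction established for α,β-unsaturated aldehydes, delivers the zinc acetylide to one face of the enal, forming C6–C7 and setting the C6 carbinol under catalyst control.

Step 8
Reactants: 11 methyl (4R,5E)-8-(2,2-dimethyl-5-methylidene-1,3-dioxan-4-yl)-4-hydroxy-6-methyloct-5-en-2-ynoate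
Product: 12 methyl (4S)-4-{(2R,3R)-3-[2-(2,2-dimethyl-5-methylidene-1,3-dioxan-4-yl)ethyl]-3-methyloxiran-2-yl}-4-hydroxybut-2-ynoate
Conditions: mCPBA (1.2 equiv), NaHCO3, CH2Cl2, 0 °C
Reagents that add atoms: mCPBA, OOC(=O)c1cccc(Cl)c1
Why: Hydroxyl-directed (Henbest) peracid epoxidation: the methyl group cis to the carbinol forces the carbinol C–H into the alkene plane (A1,3 strain), so the hydrogen-bonded peracid delivers oxygen to give the threo epoxy alcohol (4R,5R relative to C6); the ynoate and the acetal-flanked methylene are too electron-poor to compete.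

Step 9
Reactants: 13 (tributylstannyl)methanol
Product: 14 tributyl{[(4-methoxybenzyl)oxy]methyl}stannane
Conditions: NaH (1.2 equiv), 4-methoxybenzyl chloride (1.1 equiv), Bu4NI (cat.), THF/DMF, 0 °C → rt
Reagents that add atoms: 4-methoxybenzyl chloride, COc1ccc(CCl)cc1
Why: Williamson etherification of the stannylmethoxide gives the α-alkoxystannane that serves as a protected hydroxymethyl anion equivalent.

Step 10
Reactants: 12 methyl (4S)-4-{(2R,3R)-3-[2-(2,2-dimethyl-5-methylidene-1,3-dioxan-4-yl)ethyl]-3-methyloxiran-2-yl}-4-hydroxybut-2-ynoate; 14 tributyl{[(4-methoxybenzyl)oxy]methyl}stannane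
Product: 17 (5S)-5-{(2R,3R)-3-[2-(2,2-dimethyl-5-methylidene-1,3-dioxan-4-yl)ethyl]-3-methyloxiran-2-yl}-3-iodo-4-{[(4-methoxybenzyl)oxy]methyl}furan-2(5H)-one, via alkenylcuprate 15 (not isolated), via iodo hydroxy enoate 16 (not isolated)
Conditions: 14 (2.6 equiv), n-BuLi, THF, −78 °C; CuBr·SMe2 (1.3 equiv); then 12 pre-treated with LiHMDS (1.0 equiv), −78 °C; I2, −78 → 0 °C; aq. NH4Cl/Na2S2O3
Reagents that add atoms: stannane 14, CCCC[Sn](CCCC)(CCCC)COCc1ccc(OC)cc1; iodine, II
Why: Tin–lithium exchange and cuprate formation give an alkoxymethyl Gilman reagent that adds syn to the ynoate (carbocupration, C8 onto C7) to give 15, iodinolysis with retention gives 16 with ester and alkoxide cis, and the alkoxide closes the butenolide by lactonisation (5-exo-trig acyl substitution).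

Step 11
Reactants: 17 (5S)-5-{(2R,3R)-3-[2-(2,2-dimethyl-5-methylidene-1,3-dioxan-4-yl)ethyl]-3-methyloxiran-2-yl}-3-iodo-4-{[(4-methoxybenzyl)oxy]methyl}furan-2(5H)-one; 13 (tributylstannyl)methanol
Product: 18 (5S)-5-{(2R,3R)-3-[2-(2,2-dimethyl-5-methylidene-1,3-dioxan-4-yl)ethyl]-3-methyloxiran-2-yl}-3-(hydroxymethyl)-4-{[(4-methoxybenzyl)oxy]methyl}furan-2(5H)-one
Conditions: 13 (1.5 equiv), Pd(PPh3)4 (10 mol%), dioxane, 80 °C
Reagents that add atoms: (tributylstannyl)methanol 13, CCCC[Sn](CCCC)(CCCC)CO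
Why: Stille (Kosugi–Migita) hydroxymethylation: the α-iodo butenolide undergoes oxidative addition readily and the stannane transfers its hydroxymethyl group, placing C13 on C11.

Step 12
Reactants: 18 (5S)-5-{(2R,3R)-3-[2-(2,2-dimethyl-5-methylidene-1,3-dioxan-4-yl)ethyl]-3-methyloxiran-2-yl}-3-(hydroxymethyl)-4-{[(4-methoxybenzyl)oxy]methyl}furan-2(5H)-one
Product: 19 [(5S)-5-{(2R,3R)-3-[2-(2,2-dimethyl-5-methylidene-1,3-dioxan-4-yl)ethyl]-3-methyloxiran-2-yl}-4-{[(4-methoxybenzyl)oxy]methyl}-2-oxo-2,5-dihydrofuran-3-yl]methyl acetate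
Conditions: Ac2O, pyridine, DMAP (cat.), CH2Cl2, 0 °C
Reagents that add atoms: acetic anhydride, CC(=O)OC(C)=O
Why: DMAP-catalysed acetylation of the only free hydroxyl; it is placed after the palladium step because the product is an allylic acetate.

Step 13
Reactants: 19 [(5S)-5-{(2R,3R)-3-[2-(2,2-dimethyl-5-methylidene-1,3-dioxan-4-yl)ethyl]-3-methyloxiran-2-yl}-4-{[(4-methoxybenzyl)oxy]methyl}-2-oxo-2,5-dihydrofuran-3-yl]methyl acetate
Product: 20 [(5S)-5-{(2R,3R)-3-[3-hydroxy-4-(hydroxymethyl)pent-4-en-1-yl]-3-methyloxiran-2-yl}-4-{[(4-methoxybenzyl)oxy]methyl}-2-oxo-2,5-dihydrofuran-3-yl]methyl acetate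
Conditions: PPTS (0.2 equiv), MeOH, 0 °C → rt
Reagents that add atoms: none
Why: Mild acid-catalysed transketalisation to methanol removes the six-membered acetonide; the PMB ether, the acetate and the epoxide (deactivated by the neighbouring lactone carbinol) should survive.

Step 14
Reactants: 20 [(5S)-5-{(2R,3R)-3-[3-hydroxy-4-(hydroxymethyl)pent-4-en-1-yl]-3-methyloxiran-2-yl}-4-{[(4-methoxybenzyl)oxy]methyl}-2-oxo-2,5-dihydrofuran-3-yl]methyl acetate
Product: 21 [(5S)-5-{(2R,3R)-3-[4-(bromomethyl)-3-hydroxypent-4-en-1-yl]-3-methyloxiran-2-yl}-4-{[(4-methoxybenzyl)oxy]methyl}-2-oxo-2,5-dihydrofuran-3-yl]methyl acetate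
Conditions: CBr4 (1.15 equiv), PPh3 (1.2 equiv), CH2Cl2, −30 → 0 °C
Reagents that add atoms: carbon tetrabromide, BrC(Br)(Br)Br
Why: Appel bromination takes the unhindered primary allylic hydroxyl in preference to the secondary one at low temperature, and allylic transposition is degenerate in this 2-substituted allyl unit.

Step 15
Reactants: 21 [(5S)-5-{(2R,3R)-3-[4-(bromomethyl)-3-hydroxypent-4-en-1-yl]-3-methyloxiran-2-yl}-4-{[(4-methoxybenzyl)oxy]methyl}-2-oxo-2,5-dihydrofuran-3-yl]methyl acetate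
Product: 22 [(5S)-5-{(2R,3R)-3-[4-(bromomethyl)-3-hydroxypent-4-en-1-yl]-3-methyloxiran-2-yl}-4-(hydroxymethyl)-2-oxo-2,5-dihydrofuran-3-yl]methyl acetate
Conditions: DDQ (1.5 equiv), CH2Cl2/pH 7 buffer 10:1, 0 °C → rt
Reagents that add atoms: none
Why: Oxidative PMB ether cleavage with DDQ frees the C8 hydroxyl under neutral conditions that leave the allylic bromide, the epoxide and the acetate alone.

Step 16
Reactants: 22 [(5S)-5-{(2R,3R)-3-[4-(bromomethyl)-3-hydroxypent-4-en-1-yl]-3-methyloxiran-2-yl}-4-(hydroxymethyl)-2-oxo-2,5-dihydrofuran-3-yl]methyl acetate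
Product: 23 [(5S)-5-{(2R,3R)-3-[4-(bromomethyl)-3-oxopent-4-en-1-yl]-3-methyloxiran-2-yl}-4-formyl-2-oxo-2,5-dihydrofuran-3-yl]methyl acetate
Conditions: Dess–Martin periodinane (3 equiv), NaHCO3, CH2Cl2, 0 °C → rt; filtration through a short silica pad, used at once
Reagents that add atoms: none
Why: Dess–Martin oxidation converts the secondary allylic C1 alcohol into the 2-(bromomethyl)enone and the primary C8 alcohol into the butenolide-conjugated aldehyde in one buffered, non-nucleophilic operation, and removes the C1 stereocentre so that a single compound results.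

Step 17
Reactants: 23 [(5S)-5-{(2R,3R)-3-[4-(bromomethyl)-3-oxopent-4-en-1-yl]-3-methyloxiran-2-yl}-4-formyl-2-oxo-2,5-dihydrofuran-3-yl]methyl acetate
Product: 25 (4R,5R,6S,8S)-13-acetoxy-4,5-epoxy-8-hydroxy-1-oxogermacra-7(11),10(14)-dien-12,6-olide, via allylindium dibromide 24 (not isolated)
Conditions: In powder (3 equiv), THF/H2O 4:1, 25 °C, 23 added by syringe pump (final 2 mM)
Reagents that add atoms: none
Why: Indium inserts into the allylic C–Br bond and the 2-acylallylindium 24 adds to the C8 aldehyde through its remote methylene carbon in a six-membered cyclic SE2' transition state, so that C8–C9 forms, the alkene moves to C10=C14 and the carbocycle closes in one event. The closest known reaction type is the intramolecular Barbier (Nozaki–Hiyama-type) allylation of aldehydes by 2-(bromomethyl)acrylates used to close ten-membered germacranolide rings, with the enone here in the role of the acrylate. The closure is a 10-exo-trig addition to the formyl group (the new bond is endocyclic, the carbonyl oxygen stays outside), favoured over dimerisation by high dilution and slow addition. C8 is the only new stereocentre and is set by the aldehyde face that the tether can reach, that is by the conformation imposed by the planar butenolide and the trans-epoxide; 8S is assumed and has to be proven on 25. The step needs chemoselectivity for the aldehyde over ketone, lactone, acetate and epoxide, which the mild allylindium reagent and the high electrophilicity of the butenolide-conjugated aldehyde secure, while water protonates the indium alkoxide at once.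

Step 18
Reactants: 25 (4R,5R,6S,8S)-13-acetoxy-4,5-epoxy-8-hydroxy-1-oxogermacra-7(11),10(14)-dien-12,6-olide
Product: 27 (4R,5R,6S,8S,10R)-13-acetoxy-4,5-epoxy-8,10-dihydroxy-1-oxogermacr-7(11)-en-12,6-olide, via C10 hydroperoxide 26 (not isolated)
Conditions: Mn(dpm)3 (20 mol%), PhSiH3 (2 equiv), O2 (1 atm), i-PrOH/CH2Cl2, 0 °C; then P(OEt)3
Reagents that add atoms: dioxygen, O=O
Why: Mukaiyama-type hydrogen-atom-transfer hydration, known to turn enones into α-hydroxy ketones: the manganese hydride gives H• to the terminal methylene C14, the tertiary α-keto radical at C10 captures O2 to give 26 and phosphite reduces it; the tetrasubstituted electron-poor butenolide alkene does not accept the hydrogen atom, and O2 is expected to enter from the outer face of the ring to give 10R.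

Step 19
Reactants: 27 (4R,5R,6S,8S,10R)-13-acetoxy-4,5-epoxy-8,10-dihydroxy-1-oxogermacr-7(11)-en-12,6-olide
Product: 28 (4R,5R,6S,8S,10R)-13-acetoxy-4,5-epoxy-10-hydroxy-8-(methacryloyloxy)-1-oxogermacr-7(11)-en-12,6-olide
Conditions: methacrylic anhydride (2 equiv), Et3N, DMAP (0.1 equiv), CH2Cl2, 0 °C
Reagents that add atoms: methacrylic anhydride, C=C(C)C(=O)OC(=O)C(C)=C
Why: DMAP-catalysed (Steglich-type) acylation distinguishes the secondary C8 hydroxyl from the tertiary C10 hydroxyl; it follows the hydration because a methacrylate would itself be hydrated under the conditions of step 18.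

Step 20
Reactants: 28 (4R,5R,6S,8S,10R)-13-acetoxy-4,5-epoxy-10-hydroxy-8-(methacryloyloxy)-1-oxogermacr-7(11)-en-12,6-olide
Product: 29 glaucolide A
Conditions: Ac2O (10 equiv), DMAP (2 equiv), Et3N, CH2Cl2, 25–35 °C; neutralised silica
Reagents that add atoms: acetic anhydride, CC(=O)OC(C)=O
Why: Forcing DMAP-mediated acetylation esterifies the tertiary α-ketol hydroxyl under basic conditions free of Lewis acid, which spare the epoxide and the allylic acetate.

**Compound list**

1 | geranyl acetate | CC(C)=CCC/C(C)=C/COC(C)=O | starting material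
2 | (2E)-6,7-epoxy-3,7-dimethyloct-2-en-1-yl acetate (racemic) | CC1(C)OC1CC/C(C)=C/COC(C)=O | intermediate
3 | (2E)-6,7-dihydroxy-3,7-dimethyloct-2-en-1-yl acetate (racemic) | CC(C)(O)C(O)CC/C(C)=C/COC(C)=O | intermediate
4 | (2E)-3-methyl-6-oxohex-2-en-1-yl acetate | O=CCC/C(C)=C/COC(C)=O | intermediate
5 | methyl acrylate | C=CC(=O)OC | starting material
6 | methyl (6E)-8-acetoxy-3-hydroxy-6-methyl-2-methylideneoct-6-enoate (racemic) | C=C(C(=O)OC)C(O)CC/C(C)=C/COC(C)=O | intermediate
7 | (6E)-6-methyl-2-methylideneoct-6-ene-1,3,8-triol (racemic) | C=C(CO)C(O)CC/C(C)=C/CO | intermediate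
8 | (2E)-5-(2,2-dimethyl-5-methylidene-1,3-dioxan-4-yl)-3-methylpent-2-en-1-ol (racemic) | C=C1COC(C)(C)OC1CC/C(C)=C/CO | intermediate
9 | (2E)-5-(2,2-dimethyl-5-methylidene-1,3-dioxan-4-yl)-3-methylpent-2-enal (racemic) | C=C1COC(C)(C)OC1CC/C(C)=C/C=O | intermediate
10 | methyl propiolate | C#CC(=O)OC | starting material
11 | methyl (4R,5E)-8-(2,2-dimethyl-5-methylidene-1,3-dioxan-4-yl)-4-hydroxy-6-methyloct-5-en-2-ynoate (both dioxane epimers) | COC(=O)C#C[C@H](O)/C=C(\C)CCC1OC(C)(C)OCC1=C | intermediate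
12 | methyl (4S)-4-{(2R,3R)-3-[2-(2,2-dimethyl-5-methylidene-1,3-dioxan-4-yl)ethyl]-3-methyloxiran-2-yl}-4-hydroxybut-2-ynoate | COC(=O)C#C[C@H](O)[C@H]1O[C@]1(C)CCC2OC(C)(C)OCC2=C | intermediate
13 | (tributylstannyl)methanol | CCCC[Sn](CCCC)(CCCC)CO | starting material
14 | tributyl{[(4-methoxybenzyl)oxy]methyl}stannane | CCCC[Sn](CCCC)(CCCC)COCc1ccc(OC)cc1 | intermediate
15 | dilithium alkenyl(alkoxymethyl)cuprate alkoxide from syn-carbocupration of 12 (C8 and Cu cis) | COC(=O)/C([Cu-]COCc1ccc(OC)cc1)=C(/COCc1ccc(OC)cc1)[C@H]([O-])[C@H]1O[C@]1(C)CCC2OC(C)(C)OCC2=C.[Li+].[Li+] | intermediate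
16 | methyl (2E,4S)-4-{(2R,3R)-3-[2-(2,2-dimethyl-5-methylidene-1,3-dioxan-4-yl)ethyl]-3-methyloxiran-2-yl}-4-hydroxy-2-iodo-3-{[(4-methoxybenzyl)oxy]methyl}but-2-enoate (ester and carbinol cis; formed as its lithium alkoxide) | COC(=O)/C(I)=C(/COCc1ccc(OC)cc1)[C@H](O)[C@H]1O[C@]1(C)CCC2OC(C)(C)OCC2=C | intermediate
17 | (5S)-5-{(2R,3R)-3-[2-(2,2-dimethyl-5-methylidene-1,3-dioxan-4-yl)ethyl]-3-methyloxiran-2-yl}-3-iodo-4-{[(4-methoxybenzyl)oxy]methyl}furan-2(5H)-one | COc1ccc(COCC2=C(I)C(=O)O[C@@H]2[C@H]3O[C@]3(C)CCC4OC(C)(C)OCC4=C)cc1 | intermediate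
18 | (5S)-5-{(2R,3R)-3-[2-(2,2-dimethyl-5-methylidene-1,3-dioxan-4-yl)ethyl]-3-methyloxiran-2-yl}-3-(hydroxymethyl)-4-{[(4-methoxybenzyl)oxy]methyl}furan-2(5H)-one | COc1ccc(COCC2=C(CO)C(=O)O[C@@H]2[C@H]3O[C@]3(C)CCC4OC(C)(C)OCC4=C)cc1 | intermediate
19 | [(5S)-5-{(2R,3R)-3-[2-(2,2-dimethyl-5-methylidene-1,3-dioxan-4-yl)ethyl]-3-methyloxiran-2-yl}-4-{[(4-methoxybenzyl)oxy]methyl}-2-oxo-2,5-dihydrofuran-3-yl]methyl acetate | COc1ccc(COCC2=C(COC(C)=O)C(=O)O[C@@H]2[C@H]3O[C@]3(C)CCC4OC(C)(C)OCC4=C)cc1 | intermediate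
20 | [(5S)-5-{(2R,3R)-3-[3-hydroxy-4-(hydroxymethyl)pent-4-en-1-yl]-3-methyloxiran-2-yl}-4-{[(4-methoxybenzyl)oxy]methyl}-2-oxo-2,5-dihydrofuran-3-yl]methyl acetate | COc1ccc(COCC2=C(COC(C)=O)C(=O)O[C@@H]2[C@H]3O[C@]3(C)CCC(O)C(=C)CO)cc1 | intermediate
21 | [(5S)-5-{(2R,3R)-3-[4-(bromomethyl)-3-hydroxypent-4-en-1-yl]-3-methyloxiran-2-yl}-4-{[(4-methoxybenzyl)oxy]methyl}-2-oxo-2,5-dihydrofuran-3-yl]methyl acetate | COc1ccc(COCC2=C(COC(C)=O)C(=O)O[C@@H]2[C@H]3O[C@]3(C)CCC(O)C(=C)CBr)cc1 | intermediate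
22 | [(5S)-5-{(2R,3R)-3-[4-(bromomethyl)-3-hydroxypent-4-en-1-yl]-3-methyloxiran-2-yl}-4-(hydroxymethyl)-2-oxo-2,5-dihydrofuran-3-yl]methyl acetate | OCC1=C(COC(C)=O)C(=O)O[C@@H]1[C@H]2O[C@]2(C)CCC(O)C(=C)CBr | intermediate
23 | [(5S)-5-{(2R,3R)-3-[4-(bromomethyl)-3-oxopent-4-en-1-yl]-3-methyloxiran-2-yl}-4-formyl-2-oxo-2,5-dihydrofuran-3-yl]methyl acetate | O=CC1=C(COC(C)=O)C(=O)O[C@@H]1[C@H]2O[C@]2(C)CCC(=O)C(=C)CBr | intermediate
24 | allylindium dibromide derived from 23 (indium on the former bromomethyl carbon) | O=CC1=C(COC(C)=O)C(=O)O[C@@H]1[C@H]2O[C@]2(C)CCC(=O)C(=C)C[In](Br)Br | intermediate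
25 | (4R,5R,6S,8S)-13-acetoxy-4,5-epoxy-8-hydroxy-1-oxogermacra-7(11),10(14)-dien-12,6-olide | O[C@H]1CC(=C)C(=O)CC[C@@]2(C)O[C@@H]2[C@H]2OC(=O)C(COC(C)=O)=C12 | intermediate
26 | (4R,5R,6S,8S,10R)-13-acetoxy-4,5-epoxy-10-hydroperoxy-8-hydroxy-1-oxogermacr-7(11)-en-12,6-olide | O[C@H]1C[C@@](C)(OO)C(=O)CC[C@@]2(C)O[C@@H]2[C@H]2OC(=O)C(COC(C)=O)=C12 | intermediate
27 | (4R,5R,6S,8S,10R)-13-acetoxy-4,5-epoxy-8,10-dihydroxy-1-oxogermacr-7(11)-en-12,6-olide | O[C@H]1C[C@@](C)(O)C(=O)CC[C@@]2(C)O[C@@H]2[C@H]2OC(=O)C(COC(C)=O)=C12 | intermediate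
28 | (4R,5R,6S,8S,10R)-13-acetoxy-4,5-epoxy-10-hydroxy-8-(methacryloyloxy)-1-oxogermacr-7(11)-en-12,6-olide | C=C(C)C(=O)O[C@H]1C[C@@](C)(O)C(=O)CC[C@@]2(C)O[C@@H]2[C@H]2OC(=O)C(COC(C)=O)=C12 | intermediate
29 | glaucolide A, (4R,5R,6S,8S,10R)-10,13-diacetoxy-4,5-epoxy-8-(methacryloyloxy)-1-oxogermacr-7(11)-en-12,6-olide | C=C(C)C(=O)O[C@H]1C[C@@](C)(OC(C)=O)C(=O)CC[C@@]2(C)O[C@@H]2[C@H]2OC(=O)C(COC(C)=O)=C12 | target

**Step count and risks**

Total step count: 20. Longest linear sequence: 19 steps (steps 1–8 and 10–20, from 1 to 29); step 9 is a one-step side branch.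

Steps most likely to fail:

1. Step 17. The allylindium may add to the wrong face of the aldehyde and give the 8R alcohol, or dimerise instead of cyclising. The fallback for the wrong face sets out from 23 and accepts the epimer. The same cyclisation then gives (4R,5R,6S,8R)-13-acetoxy-4,5-epoxy-8-hydroxy-1-oxogermacra-7(11),10(14)-dien-12,6-olide F1. Hydration as in step 18 passes through the C10 hydroperoxide of the 8R series F2 to the (8R,10R)-diol F3, provided C10 is again formed as 10R. A Mitsunobu esterification of F3 with methacrylic acid (PPh3, DIAD, toluene, 0 °C) then inverts C8 and installs the ester in one operation; the tertiary C10 hydroxyl does not react. The fallback comes back to the route at 28.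

2. Step 18. Capture of the planar C10 radical by O2 may show poor facial selectivity, or the radical may simply be reduced to the 10-methyl ketone. The fallback sets out from 25 and replaces radical oxygenation by a reagent-controlled epoxidation of an enol ether. Excess Et3SiH with Wilkinson's catalyst (toluene, 50 °C) silylates the C8 hydroxyl and adds 1,4 to the enone, giving the 1,8-bis(triethylsilyloxy)germacra-1(10),7(11)-diene F4. Shi epoxidation of the enol silane (chiral fructose-derived ketone, Oxone, buffered MeCN/dimethoxymethane/water, 0 °C; catalyst enantiomer chosen for 10R) gives, after collapse of the silyloxy epoxide, the 8-O-triethylsilyl 10-hydroxy ketone F5. Buffered HF·pyridine removes the silyl ether and the fallback comes back at 27.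

3. Step 10. The lithium alkoxide next to the epoxide may trigger Payne-type migration or opening of the epoxide by the cuprate, and the alkoxymethyl cuprate may decompose before it adds. The fallback sets out from 11, which has no epoxide yet, and introduces the epoxide late under reagent control. The one-pot sequence of step 10 applied to 11 passes through the alkenylcuprate of the enyne series F6 and the iodo hydroxy enoate of the enyne series F7 to the (5R)-iodobutenolide with the intact E-alkene F8. Stille hydroxymethylation with 13 as in step 11 gives the 3-(hydroxymethyl)butenolide with the intact E-alkene F9. Shi epoxidation of the trisubstituted C4=C5 alkene of F9 (ketone enantiomer chosen for 4R,5R; the butenolide alkene and the 1,1-disubstituted methylene are poor substrates) then brings the fallback back at 18.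

Further compounds
F1 | step 17 | (4R,5R,6S,8R)-13-acetoxy-4,5-epoxy-8-hydroxy-1-oxogermacra-7(11),10(14)-dien-12,6-olide | O[C@@H]1CC(=C)C(=O)CC[C@@]2(C)O[C@@H]2[C@H]2OC(=O)C(COC(C)=O)=C12
F2 | step 17 | (4R,5R,6S,8R,10R)-13-acetoxy-4,5-epoxy-10-hydroperoxy-8-hydroxy-1-oxogermacr-7(11)-en-12,6-olide | O[C@@H]1C[C@@](C)(OO)C(=O)CC[C@@]2(C)O[C@@H]2[C@H]2OC(=O)C(COC(C)=O)=C12
F3 | step 17 | (4R,5R,6S,8R,10R)-13-acetoxy-4,5-epoxy-8,10-dihydroxy-1-oxogermacr-7(11)-en-12,6-olide | O[C@@H]1C[C@@](C)(O)C(=O)CC[C@@]2(C)O[C@@H]2[C@H]2OC(=O)C(COC(C)=O)=C12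
F4 | step 18 | (4R,5R,6S,8S)-13-acetoxy-4,5-epoxy-1,8-bis(triethylsilyloxy)germacra-1(10),7(11)-dien-12,6-olide (enol ether geometry not assigned) | CC[Si](CC)(CC)O[C@H]1CC(C)=C(O[Si](CC)(CC)CC)CC[C@@]2(C)O[C@@H]2[C@H]2OC(=O)C(COC(C)=O)=C12
F5 | step 18 | (4R,5R,6S,8S,10R)-13-acetoxy-4,5-epoxy-10-hydroxy-1-oxo-8-(triethylsilyloxy)germacr-7(11)-en-12,6-olide | CC[Si](CC)(CC)O[C@H]1C[C@@](C)(O)C(=O)CC[C@@]2(C)O[C@@H]2[C@H]2OC(=O)C(COC(C)=O)=C12
F6 | step 10 | dilithium alkenyl(alkoxymethyl)cuprate alkoxide from syn-carbocupration of 11 | COC(=O)/C([Cu-]COCc1ccc(OC)cc1)=C(/COCc1ccc(OC)cc1)[C@H]([O-])/C=C(\C)CCC1OC(C)(C)OCC1=C.[Li+].[Li+]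
F7 | step 10 | methyl (2E,4R,5E)-8-(2,2-dimethyl-5-methylidene-1,3-dioxan-4-yl)-4-hydroxy-2-iodo-3-{[(4-methoxybenzyl)oxy]methyl}-6-methylocta-2,5-dienoate | COC(=O)/C(I)=C(/COCc1ccc(OC)cc1)[C@H](O)/C=C(\C)CCC1OC(C)(C)OCC1=C
F8 | step 10 | (5R)-5-[(1E)-4-(2,2-dimethyl-5-methylidene-1,3-dioxan-4-yl)-2-methylbut-1-en-1-yl]-3-iodo-4-{[(4-methoxybenzyl)oxy]methyl}furan-2(5H)-one | COc1ccc(COCC2=C(I)C(=O)O[C@@H]2/C=C(\C)CCC3OC(C)(C)OCC3=C)cc1
F9 | step 10 | (5R)-5-[(1E)-4-(2,2-dimethyl-5-methylidene-1,3-dioxan-4-yl)-2-methylbut-1-en-1-yl]-3-(hydroxymethyl)-4-{[(4-methoxybenzyl)oxy]methyl}furan-2(5H)-one | COc1ccc(COCC2=C(CO)C(=O)O[C@@H]2/C=C(\C)CCC3OC(C)(C)OCC3=C)cc1
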